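**Retrosynthetic overview**

1. Target 13 is 1-(4-hydroxy-3-methoxyphenyl)hexadecane-3,5-dione (no stereocentre); the last disconnection is the O–Si bond of the phenol TBS ether 12.
2. Key disconnection: C3–C4 of the 3,5-dione, made by a biomimetic decarboxylative Claisen condensation. C3 arrives as the acyl imidazolide of O-TBS-dihydroferulic acid (a stand-in for the coenzyme A thioester). C4 arrives as C2 of 3-oxotetradecanoic acid 8, whose carboxyl group is a traceless activating group lost as CO2 in the same operation.
3. Enabling feature: the C4 methylene lies between the C3 and C5 carbonyls, so it can carry a carboxyl group as a third acyl substituent and be acylated as a magnesium-chelated enolate. This is how plant polyketide synthases of the curcuminoid synthase type are presumed to build gingerdiones from a (dihydro)feruloyl thioester and a 3-oxo fatty acid.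
4. Acid 8 (C4–C16 plus the sacrificial carboxyl) is disconnected at C4–C5 to dodecanoyl chloride and Meldrum's acid; acid 3 comes from dihydroferulic acid by silylation.
5. Rings: the guaiacol ring is bought intact and no ring of the target is formed. The only ring made is the temporary six-membered magnesium chelate (Mg, O, C5, C4, carboxyl C, O) of the key step, opened again on work-up.

Key step: step 5

Remark: the β-dicarbonyl compounds 7, 8, 11, 12 and 13 are written as keto tautomers although they should be largely enolized; 6 is written as its enol and 10 as a covalent chelate.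

**Route**

Step 1
Reactants: 1 dihydroferulic acid [3-(4-hydroxy-3-methoxyphenyl)propanoic acid]
Product: 3 3-[4-(tert-butyldimethylsilyloxy)-3-methoxyphenyl]propanoic acid, via silyl ester silyl ether 2 (not isolated)
Conditions: TBSCl (2.3 equiv), imidazole (5 equiv), DMF, rt; then AcOH/THF/H2O (3:1:1), rt
Reagents that add atoms: tert-butyldimethylsilyl chloride (TBSCl), CC(C)(C)[Si](C)(C)Cl
Why: Exhaustive silylation (Corey conditions) should give silyl ester and aryl silyl ether, and the far more labile silyl ester should then be hydrolysed selectively by aqueous acetic acid, which leaves the aryl TBS ether intact.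

Step 2
Reactants: 4 dodecanoyl chloride (lauroyl chloride); 5 Meldrum's acid (2,2-dimethyl-1,3-dioxane-4,6-dione)
Product: 6 5-(1-hydroxydodecylidene)-2,2-dimethyl-1,3-dioxane-4,6-dione
Conditions: pyridine (2.2 equiv), CH2Cl2, 0 °C to rt; 1 M HCl wash
Reagents that add atoms: none
Why: C-acylation of the highly acidic Meldrum's acid by an acid chloride with pyridine (first stage of the Oikawa–Yonemitsu β-keto ester synthesis) should give the enolic acyl Meldrum's acid.

Step 3
Reactants: 6 5-(1-hydroxydodecylidene)-2,2-dimethyl-1,3-dioxane-4,6-dione
Product: 7 methyl 3-oxotetradecanoate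
Conditions: MeOH, reflux
Reagents that add atoms: methanol, CO
Why: Thermal alcoholysis of an acyl Meldrum's acid (second stage of the Oikawa–Yonemitsu synthesis) should deliver the methyl β-keto ester with loss of acetone and carbon dioxide.

Step 4
Reactants: 7 methyl 3-oxotetradecanoate
Product: 8 3-oxotetradecanoic acid
Conditions: 1 M NaOH aq. (1.5 equiv), THF, 0 °C to rt; then 1 M HCl, 0 °C; extraction and crystallisation below 25 °C, storage at −20 °C
Reagents that add atoms: sodium hydroxide, [Na+].[OH-]
Why: Saponification of a β-keto methyl ester at or below room temperature followed by cold acidification is the standard access to crystalline long-chain 3-oxo acids, which lose carbon dioxide only on warming.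

Step 5
Reactants: 3 3-[4-(tert-butyldimethylsilyloxy)-3-methoxyphenyl]propanoic acid; 8 3-oxotetradecanoic acid
Product: 12 1-[4-(tert-butyldimethylsilyloxy)-3-methoxyphenyl]hexadecane-3,5-dione, via acyl imidazolide 9 (not isolated), via magnesium chelate 10 (not isolated), via 2-acyl-3-oxotetradecanoic acid 11 (not isolated)
Conditions: 3, CDI (1.05 equiv), THF, rt (gives 9); separately 8 (1.5 equiv), MgCl2 (1.5 equiv), Et3N (3 equiv), MeCN, 0 °C to rt (gives 10); solution of 9 added to 10, rt to 40 °C; then 1 M HCl, 0 °C to rt
Reagents that add atoms: none
Why: Proposed new method: MgCl2/Et3N should convert 8 into its six-membered magnesium chelate 10 (enolate oxygen and carboxylate on one magnesium), whose central carbon attacks the acyl imidazolide 9 and expels imidazole to give the carboxylate of 11; this loses CO2 through a cyclic six-centre transition state, in the flask or at the latest on acidification, because the electron pair left behind is delocalized over two ketones, and the magnesium diketonate of 12 results. The closest known reaction type is the decarboxylative Claisen condensation of magnesium malonate half-esters with acyl imidazolides (Masamune–Brooks β-keto ester synthesis) and of substituted malonic acid half oxyesters with acyl donors; new is the use of a 3-oxo acid in place of the malonic half-ester, which copies the way curcuminoid-synthase-type enzymes are presumed to join a (dihydro)feruloyl thioester to a 3-oxo fatty acid. No ring of the product is closed (the chelate ring of 10 is temporary and is opened on work-up) and no stereocentre is created, since C2 of 11 is a transient, enolized centre that disappears with the carboxyl group. The step needs C- over O-acylation, which chelation of both oxygens to magnesium should secure; acylation at the future C4 and not at C6, which is secured because only the carbon between carboxylate and ketone is doubly activated; and mono-acylation, which is secured by using 9 as the limiting partner and by the low nucleophilicity of the magnesium diketonate of 12. The 3-oxo acid is a stronger carbon acid than the malonic half-ester of the precedent, so soft enolization should be easier, and its carboxylate form should be slow to lose CO2 before it is acylated.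

Step 6
Reactants: 12 1-[4-(tert-butyldimethylsilyloxy)-3-methoxyphenyl]hexadecane-3,5-dione
Product: 13 [12]-gingerdione [1-(4-hydroxy-3-methoxyphenyl)hexadecane-3,5-dione]
Conditions: Bu4NF (1.2 equiv), AcOH (1.5 equiv), THF, 0 °C
Reagents that add atoms: none
Why: Fluoride-induced cleavage of an aryl silyl ether, buffered with acetic acid so that the 1,3-diketone is not exposed to strongly basic fluoride, should free the phenol.

**Compound list**

1 | dihydroferulic acid, 3-(4-hydroxy-3-methoxyphenyl)propanoic acid | OC(=O)CCc1ccc(O)c(OC)c1 | starting material
2 | tert-butyldimethylsilyl 3-[4-(tert-butyldimethylsilyloxy)-3-methoxyphenyl]propanoate | CC(C)(C)[Si](C)(C)OC(=O)CCc1ccc(O[Si](C)(C)C(C)(C)C)c(OC)c1 | intermediate (not isolated)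
3 | 3-[4-(tert-butyldimethylsilyloxy)-3-methoxyphenyl]propanoic acid | OC(=O)CCc1ccc(O[Si](C)(C)C(C)(C)C)c(OC)c1 | intermediate
4 | dodecanoyl chloride | CCCCCCCCCCCC(=O)Cl | starting material
5 | Meldrum's acid, 2,2-dimethyl-1,3-dioxane-4,6-dione | CC1(C)OC(=O)CC(=O)O1 | starting material
6 | 5-(1-hydroxydodecylidene)-2,2-dimethyl-1,3-dioxane-4,6-dione | CCCCCCCCCCCC(O)=C1C(=O)OC(C)(C)OC1=O | intermediate
7 | methyl 3-oxotetradecanoate | CCCCCCCCCCCC(=O)CC(=O)OC | intermediate
8 | 3-oxotetradecanoic acid | CCCCCCCCCCCC(=O)CC(=O)O | intermediate
9 | 1-{3-[4-(tert-butyldimethylsilyloxy)-3-methoxyphenyl]propanoyl}-1H-imidazole | O=C(CCc1ccc(O[Si](C)(C)C(C)(C)C)c(OC)c1)n1ccnc1 | intermediate (not isolated)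
10 | magnesium chelate of the 3-oxotetradecanoate dianion (magnesium 3-oxidotetradec-2-enoate) | CCCCCCCCCCCC1=CC(=O)O[Mg]O1 | intermediate (not isolated)
11 | 2-{3-[4-(tert-butyldimethylsilyloxy)-3-methoxyphenyl]propanoyl}-3-oxotetradecanoic acid (racemic, enolized, centre not defined) | CCCCCCCCCCCC(=O)C(C(=O)O)C(=O)CCc1ccc(O[Si](C)(C)C(C)(C)C)c(OC)c1 | intermediate (not isolated)
12 | 1-[4-(tert-butyldimethylsilyloxy)-3-methoxyphenyl]hexadecane-3,5-dione | CCCCCCCCCCCC(=O)CC(=O)CCc1ccc(O[Si](C)(C)C(C)(C)C)c(OC)c1 | intermediate
13 | [12]-gingerdione, 1-(4-hydroxy-3-methoxyphenyl)hexadecane-3,5-dione | CCCCCCCCCCCC(=O)CC(=O)CCc1ccc(O)c(OC)c1 | target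

**Step count and risks**

Total step count: 6. Longest linear sequence: 5 steps (steps 2, 3, 4, 5 and 6, from 4 and 5 to 13).

Steps most likely to fail:

Step 5 (proposed new method). The 3-oxo acid may lose carbon dioxide before it is acylated, and O-acylation or a second acylation of the chelated enolate may compete, so that conversion to the diketone is eroded. The fallback uses known chemistry, sets out from 6 and 3 and comes back to the route at 11. Thermal alcoholysis of 6 with benzyl alcohol (toluene, reflux) should give benzyl 3-oxotetradecanoate F1. Acid 3 is converted with oxalyl chloride and catalytic DMF (CH2Cl2, 0 °C) into 3-[4-(tert-butyldimethylsilyloxy)-3-methoxyphenyl]propanoyl chloride F2. C-acylation of F1 with F2 under MgCl2/pyridine in CH2Cl2 (Rathke conditions) should give benzyl 2-{3-[4-(tert-butyldimethylsilyloxy)-3-methoxyphenyl]propanoyl}-3-oxotetradecanoate F3. Hydrogenolysis of the benzyl ester (H2, 10% Pd/C, EtOAc, rt), to which the aryl silyl ether is inert, frees the acid 11, which loses carbon dioxide to 12 as in step 5.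

Step 4. Carbon dioxide may be lost during acidification and isolation of the free 3-oxo acid, and retro-Claisen cleavage may occur under hydroxide. The fallback sets out from 6 and comes back at 8. Alcoholysis of 6 with tert-butanol (toluene, 90 °C) should give tert-butyl 3-oxotetradecanoate F4, and non-aqueous acidolysis (TFA/CH2Cl2, 0 °C to rt, evaporation below 25 °C) should release 8 without any basic or aqueous stage.

Step 1. Silyl ester and aryl silyl ether may be differentiated incompletely in the hydrolytic work-up, with loss of the phenol protecting group or survival of the silyl ester. The fallback sets out from 1 and comes back at 3. Selective carboxylate alkylation (benzyl bromide, KHCO3, DMF, rt) should give benzyl 3-(4-hydroxy-3-methoxyphenyl)propanoate F5. Silylation of the phenol (TBSCl, imidazole, DMF) should give benzyl 3-[4-(tert-butyldimethylsilyloxy)-3-methoxyphenyl]propanoate F6. Hydrogenolysis (H2, 10% Pd/C, EtOAc, rt) should then give 3 under neutral conditions.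

**Further compounds**

F1 | step 5 | benzyl 3-oxotetradecanoate | CCCCCCCCCCCC(=O)CC(=O)OCc1ccccc1
F2 | step 5 | 3-[4-(tert-butyldimethylsilyloxy)-3-methoxyphenyl]propanoyl chloride | O=C(Cl)CCc1ccc(O[Si](C)(C)C(C)(C)C)c(OC)c1
F3 | step 5 | benzyl 2-{3-[4-(tert-butyldimethylsilyloxy)-3-methoxyphenyl]propanoyl}-3-oxotetradecanoate (racemic, enolized) | CCCCCCCCCCCC(=O)C(C(=O)OCc1ccccc1)C(=O)CCc1ccc(O[Si](C)(C)C(C)(C)C)c(OC)c1
F4 | step 4 | tert-butyl 3-oxotetradecanoate | CCCCCCCCCCCC(=O)CC(=O)OC(C)(C)C
F5 | step 1 | benzyl 3-(4-hydroxy-3-methoxyphenyl)propanoate | O=C(CCc1ccc(O)c(OC)c1)OCc1ccccc1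
F6 | step 1 | benzyl 3-[4-(tert-butyldimethylsilyloxy)-3-methoxyphenyl]propanoate | O=C(CCc1ccc(O[Si](C)(C)C(C)(C)C)c(OC)c1)OCc1ccccc1
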